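**Retrosynthetic overview**

1. Target 29 ← desilylation, allylic oxidation at C6, dehydration of the C8 carbinol and two acylations ← tricyclic hydroxy ketone 20 (ketone at C11, free OH on C1, silyl ether on C2).
2. 20 ← monocyclic epoxy keto aldehyde 17 in one operation: bond C1–C2 (aldol, closes the seven-membered ring), then bond C9–C10 (enolate opens the epoxide, closes the cyclobutane); both C10 epimers converge.
3. Enabling feature: C11 is a ketone whose two α-carbons are C1 and C10, the very atoms that must bond to C2 and C9. C2 is a non-enolisable aldehyde on quaternary C3, C9 is an epoxide carbon of ring A (C4–C9) with its oxygen trans to both side chains, and the silyl group on O–C1 can move to O–C2.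
4. 17 ← (1S,4R)-p-mentha-2,8-dien-1-ol 1 (supplies ring A, the C8 methyl, C10 and C11): Ireland–Claisen rearrangement of its isobutyrate sets C3–C4 cis to the C5 side chain; then hydroboration, hydroxymethylation (C1), oxidation, epoxidation.
5. Ring order: ring A (six-membered, from the terpene) → seven-membered and four-membered rings together in step 10 → enone of ring A last.

Key step: step 10

Remark: atom numbers C1–C11 are the ring carbons of the target: C1 (angelate carbinol), C2 (free carbinol), C3 (CMe2), C4 and C5 (cyclobutane CH), C6 (ketone), C7=C8(CH3), C9 (cyclobutane CH), C10 (quaternary C–CH3), C11 (isovalerate carbinol).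
Remark: C10 (from step 3) and C11 (steps 5 to 7) are carried as epimer mixtures and their SMILES bear no descriptor there; C11 is oxidised in step 8 and C10 is planarised in step 10.

**Step 1**
Reactants: 1 (1S,4R)-1-methyl-4-(prop-1-en-2-yl)cyclohex-2-en-1-ol; 2 2-methylpropanoyl chloride
Product: 3 (1S,4R)-1-methyl-4-(prop-1-en-2-yl)cyclohex-2-en-1-yl 2-methylpropanoate
Conditions: n-BuLi, THF, −78 °C; then 2, −78 → 0 °C
Reagents that add atoms: none
Why: O-acylation of the lithium alkoxide (nucleophilic acyl substitution) esterifies the tertiary allylic alcohol without the ionisation that acidic conditions would cause; no stereocentre is touched.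

**Step 2**
Reactants: 3 isobutyrate of 1
Product: 6 2-methyl-2-[(1S,6R)-3-methyl-6-(prop-1-en-2-yl)cyclohex-2-en-1-yl]propanoic acid, via silyl ketene acetal 4 (not isolated), via trimethylsilyl ester 5 (not isolated)
Conditions: LiN(i-Pr)2, Me3SiCl, THF/HMPA, −78 → 65 °C; then 1 M HCl
Reagents that add atoms: none
Why: Ireland–Claisen rearrangement; the [3,3] shift of the symmetric silyl ketene acetal is suprafacial, so the C3–C4 bond should form on the ring face that carried the ester oxygen, i.e. cis to the isopropenyl group on C5, creating quaternary C3, stereocentre C4 and the C8=C9 alkene.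

**Step 3**
Reactants: 6 Claisen acid
Product: 8 hydroxy acid (6 with CH(CH3)CH2OH on C5), via organoborane 7 (not isolated)
Conditions: 9-BBN (2.3 equiv), THF, 0 → 25 °C; then NaOH, H2O2, 0 → 25 °C; HCl to pH 3
Reagents that add atoms: hydrogen peroxide, OO
Why: hydroboration–oxidation; 9-BBN should take the 1,1-disubstituted isopropenyl alkene and leave the trisubstituted ring alkene, placing oxygen on the terminal carbon (C11), while the acid only consumes one hydride; C10 forms as an epimer mixture.

**Step 4**
Reactants: 8 hydroxy acid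
Product: 9 aldehyde acid (CH(CH3)CHO on C5)
Conditions: Dess–Martin periodinane, NaHCO3, CH2Cl2, 0 → 25 °C
Reagents that add atoms: none
Why: Dess–Martin oxidation of the primary alcohol stops at the aldehyde and tolerates the carboxylic acid and the alkene.

**Step 5**
Reactants: 9 aldehyde acid; 10 (chloromethyl)(isopropoxy)dimethylsilane
Product: 13 dihydroxy acid (CH(CH3)CH(OH)CH2OH on C5), via Grignard reagent 11 (not isolated), via hydroxysilane 12 (not isolated)
Conditions: 10, Mg, THF, 25 °C; then 9 (0.28 equiv), 0 °C; then KF, KHCO3, H2O2, THF/MeOH, 25 °C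
Reagents that add atoms: hydrogen peroxide, OO
Why: Grignard addition of the silylmethyl anion to the aldehyde followed by Tamao oxidation of the C–Si bond is a hydroxymethylation that brings in C1; the magnesium carboxylate is inert and the new C11 carbinol is formed unselectively.

**Step 6**
Reactants: 13 dihydroxy acid
Product: 14 triethylsilyl ester of the acid bearing CH(CH3)CH(OH)CH2OSiEt3 on C5
Conditions: Et3SiCl (2.2 equiv), imidazole, CH2Cl2, −40 °C
Reagents that add atoms: chlorotriethylsilane, CC[Si](Cl)(CC)CC
Why: silylation; the carboxylic acid and the primary hydroxyl should react well before the hindered secondary carbinol at C11.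

**Step 7**
Reactants: 14 silyl ester silyl ether
Product: 15 diol (CMe2CH2OH on C4; CH(CH3)CH(OH)CH2OSiEt3 on C5)
Conditions: LiAlH4, Et2O, 0 °C
Reagents that add atoms: none
Why: hydride reduction of the silyl ester to the neopentyl alcohol; the silyl ether and both alkenes are inert to LiAlH4 at 0 °C.

**Step 8**
Reactants: 15 diol
Product: 16 keto aldehyde (CMe2CHO on C4; CH(CH3)C(=O)CH2OSiEt3 on C5)
Conditions: Dess–Martin periodinane (3 equiv), NaHCO3, CH2Cl2, 0 → 25 °C
Reagents that add atoms: none
Why: double Dess–Martin oxidation gives the non-enolisable C2 aldehyde and the α-silyloxy ketone at C11 in one operation.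

**Step 9**
Reactants: 16 keto aldehyde
Product: 17 epoxy keto aldehyde (C8–C9 epoxide trans to both side chains)
Conditions: dimethyldioxirane, acetone, −30 °C
Reagents that add atoms: dimethyldioxirane, CC1(C)OO1
Why: neutral oxygen transfer to the electron-rich trisubstituted alkene should outrun aldehyde oxidation, and the reagent should approach anti to the quaternary substituent on the neighbouring C4, which puts the oxygen on the face opposite to C10, as the rear-side attack of step 10 requires.

**Step 10**
Reactants: 17 epoxy keto aldehyde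
Product: 20 tricyclic hydroxy ketone (C11 ketone; OH on C1; OSiEt3 on C2; tertiary OH on C8), via lithium aldolate 18 (not isolated), via silyl-shifted lithium alkoxide 19 (not isolated)
Conditions: LiN(i-Pr)2 (2.3 equiv), THF, −78 → 25 °C; AcOH, −20 °C
Reagents that add atoms: none
Why: Mechanism: LiN(i-Pr)2 removes the kinetically and thermodynamically favoured proton at C1 (the C2 aldehyde on quaternary C3 cannot enolise), the chelated Z-enolate adds to C2 (intramolecular aldol addition, 7-enolexo, closing ring C1–C2–C3–C4–C5–C10–C11), the lithium aldolate takes the triethylsilyl group from the neighbouring oxygen (1,4 O-to-O silyl migration), and the second equivalent of base forms the only enolate left, C10=C11, which opens the epoxide at C9 from the rear (4-exo-tet enolate alkylation, closing the cyclobutane C4–C5–C10–C9). The closest known reaction types are aldol additions of α-silyloxy ketone enolates with silyl transfer to the aldolate, epoxynitrile-type enolate–epoxide cyclisations that give cyclobutanes in preference to cyclopentanes, and the enolate alkylations that close bicyclo[3.1.1]heptanones. C1 and C2 are set in the aldol on the cis-fused chair (C3 equatorial on C4, C10 axial on C5), where both oxygens are expected to take pseudo-equatorial sites, which is the 1,2-trans arrangement with O–C2 on the side of C9; C9 is inverted, C8 keeps the epoxide configuration, and C10 is set by the tether, because C11 is held in the seven-membered ring and the methyl group can only point toward the C6–C7–C8 bridge. Both C10 epimers of 17 therefore converge on one product, since C10 is planar when the bond is made. The step needs C-alkylation at C9 and not attack at tertiary C8 (5-endo) or O-alkylation, which would place the C10=C11 bond at a bridgehead; it also needs the C2 oxygen to be silylated before the mixture warms, because a free alkoxide there could open the epoxide in a 5-exo mode, whereas the alkoxide on C1 could reach C9 only through a seven-membered ring. The silyl shift is expected to run downhill because it leaves the more stabilised, carbonyl-chelated alkoxide on C1 and makes the aldol irreversible.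

**Step 11**
Reactants: 20 tricyclic hydroxy ketone; 21 (Z)-2-methylbut-2-enoic acid (angelic acid)
Product: 23 C1 angelate of 20, via mixed anhydride 22 (not isolated)
Conditions: 21, 2,4,6-trichlorobenzoyl chloride, Et3N, toluene, 25 °C; then 20, 60 °C
Reagents that add atoms: none
Why: Yamaguchi esterification without DMAP acylates the only reactive hydroxyl (secondary, on C1) and should keep the Z geometry of the angelate; the tertiary C8 hydroxyl is inert.

**Step 12**
Reactants: 23 angelate ketone
Product: 24 C11 alcohol (OH on C11 cis to the angelate on C1)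
Conditions: NaBH4, CeCl3·7H2O, MeOH, −78 → −40 °C
Reagents that add atoms: none
Why: Luche reduction; the two faces of the seven-membered ring are otherwise nearly equivalent, so hydride should add anti to the acyloxy group on the adjacent C1 (Felkin–Anh model), which gives the C11 hydroxyl cis to O–C1, and the cold, weakly basic medium limits acyl migration.

**Step 13**
Reactants: 24 C11 alcohol; 25 3-methylbutanoyl chloride (isovaleryl chloride)
Product: 26 C11 isovalerate C1 angelate (OSiEt3 on C2; tertiary OH on C8)
Conditions: pyridine, CH2Cl2, 0 °C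
Reagents that add atoms: none
Why: acylation of the only free secondary hydroxyl with an acid chloride under weakly basic conditions, chosen so that the neighbouring angelate does not migrate; the tertiary hydroxyl does not react.

**Step 14**
Reactants: 26 diester with tertiary OH on C8
Product: 27 alkene (C7=C8, methyl on C8)
Conditions: Martin sulfurane, CH2Cl2, −20 → 0 °C
Reagents that add atoms: none
Why: sulfurane-mediated dehydration of the tertiary alcohol under cold, neutral conditions; elimination toward bridgehead C9 is forbidden by Bredt's rule, so the ring hydrogen on C7 should be lost to give the trisubstituted endocyclic alkene.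

**Step 15**
Reactants: 27 alkene
Product: 28 enone (C6 ketone conjugated with C7=C8)
Conditions: Rh2(cap)4 (cap = caprolactamate, 1 mol %), t-BuOOH, K2CO3, CH2Cl2, 25 °C
Reagents that add atoms: tert-butyl hydroperoxide, CC(C)(C)OO
Why: catalytic allylic C–H oxidation at the ring methylene C6, the same site selectivity that turns α-pinene into verbenone; the bridgehead C9–H cannot give an enone and the electron-poor angelate alkene should not react.

**Step 16**
Reactants: 28 silyl-protected enone
Product: 29 CNP0151972.1 (target)
Conditions: HF·pyridine, pyridine, THF, 0 °C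
Reagents that add atoms: none
Why: fluoride-driven cleavage of the triethylsilyl ether under buffered conditions that leave both esters and the enone intact; no stereocentre is touched.

**Compound list**

1 | (1S,4R)-1-methyl-4-(prop-1-en-2-yl)cyclohex-2-en-1-ol (OH cis to isopropenyl) | O[C@]1(C)C=C[C@H](C(C)=C)CC1 | starting material
2 | 2-methylpropanoyl chloride | CC(C)C(Cl)=O | starting material
3 | (1S,4R)-1-methyl-4-(prop-1-en-2-yl)cyclohex-2-en-1-yl 2-methylpropanoate | CC(C)C(=O)O[C@]1(C)C=C[C@H](C(C)=C)CC1 | intermediate
4 | trimethylsilyl ketene acetal of 3 | CC(C)=C(O[Si](C)(C)C)O[C@]1(C)C=C[C@H](C(C)=C)CC1 | intermediate (not isolated)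
5 | trimethylsilyl ester of 6 | C[Si](C)(C)OC(=O)C(C)(C)[C@@H]1[C@H](C(C)=C)CCC(C)=C1 | intermediate (not isolated)
6 | 2-methyl-2-[(1S,6R)-3-methyl-6-(prop-1-en-2-yl)cyclohex-2-en-1-yl]propanoic acid (side chains cis) | OC(=O)C(C)(C)[C@@H]1[C@H](C(C)=C)CCC(C)=C1 | intermediate
7 | B-alkyl-9-BBN adduct of the 9-BBN carboxylate of 6 | O=C(OB1C2CCCC1CCC2)C(C)(C)[C@@H]3[C@H](C(C)CB4C5CCCC4CCC5)CCC(C)=C3 | intermediate (not isolated)
8 | hydroxy acid: 6 with CH(CH3)CH2OH on C5 | OC(=O)C(C)(C)[C@@H]1[C@H](C(C)CO)CCC(C)=C1 | intermediate
9 | aldehyde acid: CH(CH3)CHO on C5 | OC(=O)C(C)(C)[C@@H]1[C@H](C(C)C=O)CCC(C)=C1 | intermediate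
10 | (chloromethyl)(isopropoxy)dimethylsilane | CC(C)O[Si](C)(C)CCl | starting material
11 | (isopropoxydimethylsilyl)methylmagnesium chloride | CC(C)O[Si](C)(C)C[Mg]Cl | intermediate (not isolated)
12 | hydroxysilane: CH(CH3)CH(OH)CH2SiMe2(Oi-Pr) on C5 | OC(=O)C(C)(C)[C@@H]1[C@H](C(C)C(O)C[Si](C)(C)OC(C)C)CCC(C)=C1 | intermediate (not isolated)
13 | dihydroxy acid: CH(CH3)CH(OH)CH2OH on C5 | OC(=O)C(C)(C)[C@@H]1[C@H](C(C)C(O)CO)CCC(C)=C1 | intermediate
14 | triethylsilyl ester with CH(CH3)CH(OH)CH2OSiEt3 on C5 | CC[Si](CC)(CC)OC(=O)C(C)(C)[C@@H]1[C@H](C(C)C(O)CO[Si](CC)(CC)CC)CCC(C)=C1 | intermediate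
15 | diol: CMe2CH2OH on C4, CH(CH3)CH(OH)CH2OSiEt3 on C5 | OCC(C)(C)[C@@H]1[C@H](C(C)C(O)CO[Si](CC)(CC)CC)CCC(C)=C1 | intermediate
16 | keto aldehyde: CMe2CHO on C4, CH(CH3)C(=O)CH2OSiEt3 on C5, cis, C8=C9 alkene | O=CC(C)(C)[C@@H]1[C@H](C(C)C(=O)CO[Si](CC)(CC)CC)CCC(C)=C1 | intermediate
17 | epoxy keto aldehyde: 16 with C8–C9 epoxide trans to the side chains | O=CC(C)(C)[C@@H]2[C@H](C(C)C(=O)CO[Si](CC)(CC)CC)CC[C@@]3(C)O[C@@H]23 | intermediate
18 | lithium aldolate: seven-membered ring closed, O–Li on C2, OSiEt3 on C1 | O=C1[C@H](O[Si](CC)(CC)CC)[C@@H]([O-])C(C)(C)[C@@H]2[C@H](C1C)CC[C@@]3(C)O[C@@H]23.[Li+] | intermediate (not isolated)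
19 | silyl-shifted lithium alkoxide: O–Li on C1, OSiEt3 on C2 | O=C1[C@H]([O-])[C@@H](O[Si](CC)(CC)CC)C(C)(C)[C@@H]2[C@H](C1C)CC[C@@]3(C)O[C@@H]23.[Li+] | intermediate (not isolated)
20 | tricyclic hydroxy ketone: C11 ketone, OH on C1, OSiEt3 on C2 (trans), tertiary OH on C8 | O=C1[C@H](O)[C@@H](O[Si](CC)(CC)CC)C(C)(C)[C@@H]2[C@H]3CC[C@@](C)(O)[C@@H]2[C@@]13C | intermediate
21 | (Z)-2-methylbut-2-enoic acid (angelic acid) | C/C=C(/C)C(O)=O | starting material
22 | (Z)-2-methylbut-2-enoic 2,4,6-trichlorobenzoic anhydride | C/C=C(/C)C(=O)OC(=O)c1c(Cl)cc(Cl)cc1Cl | intermediate (not isolated)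
23 | C1 angelate of 20 | O=C1[C@H](OC(=O)/C(C)=C\C)[C@@H](O[Si](CC)(CC)CC)C(C)(C)[C@@H]2[C@H]3CC[C@@](C)(O)[C@@H]2[C@@]13C | intermediate
24 | C11 alcohol, OH cis to the C1 angelate | O[C@@H]1[C@H](OC(=O)/C(C)=C\C)[C@@H](O[Si](CC)(CC)CC)C(C)(C)[C@@H]2[C@H]3CC[C@@](C)(O)[C@@H]2[C@@]13C | intermediate
25 | 3-methylbutanoyl chloride | CC(C)CC(Cl)=O | starting material
26 | C11 isovalerate C1 angelate, OSiEt3 on C2, tertiary OH on C8 | CC(C)CC(=O)O[C@@H]1[C@H](OC(=O)/C(C)=C\C)[C@@H](O[Si](CC)(CC)CC)C(C)(C)[C@@H]2[C@H]3CC[C@@](C)(O)[C@@H]2[C@@]13C | intermediate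
27 | alkene: 26 dehydrated to C7=C8 | CC(C)CC(=O)O[C@@H]1[C@H](OC(=O)/C(C)=C\C)[C@@H](O[Si](CC)(CC)CC)C(C)(C)[C@@H]2[C@H]3CC=C(C)[C@@H]2[C@@]13C | intermediate
28 | enone: C6 ketone, silyl ether on C2 | CC(C)CC(=O)O[C@@H]1[C@H](OC(=O)/C(C)=C\C)[C@@H](O[Si](CC)(CC)CC)C(C)(C)[C@@H]2[C@H]3C(=O)C=C(C)[C@@H]2[C@@]13C | intermediate
29 | CNP0151972.1 | C/C=C(/C)C(=O)O[C@@H]1[C@@H](O)C(C)(C)[C@@H]2[C@H]3C(=O)C=C(C)[C@@H]2[C@@]3(C)[C@@H]1OC(=O)CC(C)C | target

**Step count and risks**

Total step count: 16. Longest linear sequence: 16 steps (1 → 29).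

Steps most likely to fail:

1. Step 10. What may go wrong: opening of the epoxide by the C2 alkoxide before the silyl group has moved, reversal of the aldol on warming, or poor facial selectivity in the aldol (the C2 configuration cannot be corrected later, because the finished tricycle offers almost no facial bias at the seven-membered ring). Fallback, setting out from 16 and returning at 20: the two ring closures are separated so that no epoxide is present while an alkoxide sits on C2. Keto aldehyde 16 is treated with LiN(i-Pr)2 (1.1 equiv, THF, −78 → −20 °C), and the aldol with silyl transfer gives the bicyclic hydroxy ketone F1. Its ring alkene is epoxidised with dimethyldioxirane, anti to the substituent on C4, to give the epoxide F2. F2 is then cyclised with KN(SiMe3)2 (2.2 equiv, toluene, 0 → 40 °C) through the alkoxide–enolate dianion to give 20.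

2. Step 14. What may go wrong: ionisation of the tertiary carbinol next to the cyclobutane with ring fragmentation, or elimination toward the methyl group. Fallback, setting out from 26 and returning at 27: a Chugaev elimination replaces the dehydration. 26 is converted with NaH, CS2 and MeI (THF, 0 °C) into the S-methyl xanthate F3, which is heated in toluene at 110 °C; the concerted syn-elimination avoids any cationic intermediate and gives 27.

3. Step 12. What may go wrong: migration of the angeloyl group from O–C1 to the new alkoxide on C11, and loss of facial selectivity. Fallback, setting out from 20 and returning at 26: the esters are introduced in the opposite order behind a temporary ether. 20 is protected on O–C1 with 4-methoxybenzyl trichloroacetimidate and catalytic La(OTf)3 to give the ether F4. Reduction with NaBH4 (anti to the ether) gives the alcohol F5, acylation with 25 and pyridine gives the isovalerate F6, and DDQ (CH2Cl2/H2O) frees the C1 hydroxyl in F7. F7 is then esterified with 21 as in step 11 to give 26.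

**Further compounds**

F1 | step 10 | bicyclic hydroxy ketone with ring alkene (OH on C1, OSiEt3 on C2, C8=C9) | O=C1[C@H](O)[C@@H](O[Si](CC)(CC)CC)C(C)(C)[C@@H]2[C@H](C1C)CCC(C)=C2
F2 | step 10 | epoxide of F1 (C8–C9 epoxide trans to the ring fusion substituents) | O=C1[C@H](O)[C@@H](O[Si](CC)(CC)CC)C(C)(C)[C@@H]2[C@H](C1C)CC[C@@]3(C)O[C@@H]23
F3 | step 14 | S-methyl xanthate of the C8 carbinol of 26 | CC(C)CC(=O)O[C@@H]1[C@H](OC(=O)/C(C)=C\C)[C@@H](O[Si](CC)(CC)CC)C(C)(C)[C@@H]2[C@H]3CC[C@@](C)(OC(=S)SC)[C@@H]2[C@@]13C
F4 | step 12 | 4-methoxybenzyl ether of 20 on O–C1 | O=C1[C@H](OCc4ccc(OC)cc4)[C@@H](O[Si](CC)(CC)CC)C(C)(C)[C@@H]2[C@H]3CC[C@@](C)(O)[C@@H]2[C@@]13C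
F5 | step 12 | C11 alcohol of F4 (OH cis to the ether on C1) | O[C@@H]1[C@H](OCc4ccc(OC)cc4)[C@@H](O[Si](CC)(CC)CC)C(C)(C)[C@@H]2[C@H]3CC[C@@](C)(O)[C@@H]2[C@@]13C
F6 | step 12 | C11 isovalerate of F5 | CC(C)CC(=O)O[C@@H]1[C@H](OCc4ccc(OC)cc4)[C@@H](O[Si](CC)(CC)CC)C(C)(C)[C@@H]2[C@H]3CC[C@@](C)(O)[C@@H]2[C@@]13C
F7 | step 12 | C11 isovalerate with free OH on C1 | CC(C)CC(=O)O[C@@H]1[C@H](O)[C@@H](O[Si](CC)(CC)CC)C(C)(C)[C@@H]2[C@H]3CC[C@@](C)(O)[C@@H]2[C@@]13C
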